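The constants of this scheme were hidden from me, so I took the one I needed from the readings. On the list of suspects, the enzyme Z takes up E as X, X takes up G as D, and D gives J and Z back.

all flasks: E 0.050 M

| run | G | Z | remark | time |
|---|---|---|---|---|
| Friday's | 0.075 M | 5 µM | run made earlier |  |
| Thursday's | 0.075 M | 3.4 µM | run made earlier |  |
| Saturday's | 0.075 M | 7.5 µM | run made earlier |  |
| zeta | 0.0750 M (fed, over 40.0 h) | 5.0 µM | a stirred flask in which G is dosed at a steady rate over 40.0 h without added volume, worked up at 40 h | 40 h |
| epsilon | 0.0750 M | 5.0 µM | a single well-mixed tank run continuously and read at steady state, 400 h in it on average |  |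
| alpha | 0.0750 M | 5.0 µM | a single well-mixed tank run continuously and read at steady state, 40 h in it on average |  |
| eta | 0.0750 M | 5.0 µM | a closed flask charged with all of it at once and left for 40 h | 40 h |

| run | time / h | J / % |
|---|---|---|
| Friday's | 4.00 | 14.8 |
| Friday's | 10.0 | 33.0 |
| Friday's | 20.0 | 56.6 |
| Friday's | 30.0 | 71.5 |
| Friday's | 40.0 | 81.8 |
| Thursday's | 4.00 | 10.1 |
| Thursday's | 8.00 | 19.0 |
| Thursday's | 15.0 | 34.2 |
| Thursday's | 25.0 | 49.4 |
| Thursday's | 50.0 | 73.9 |
| Saturday's | 10.0 | 45.4 |
| Saturday's | 20.0 | 71.4 |
| Saturday's | 30.0 | 85.1 |
| Saturday's | 40.0 | 91.2 |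
| Saturday's | 50.0 | 92.6 |

(readings scatter by 0.5 percentage points)

- percentages count the E that a species holds: one Q or L counts as two
- the stated concentrations are those of everything mixed, before any reaction; amounts are the same in each set-up
- on the list of suspects stand: D -> Z + J; E + Z <-> X; E + J -> L; G + X <-> D; 2 D -> Q
- the feed brings no volume worth counting
- the earlier runs were made in a closed, stirred flask

1. order of the set-ups by the amount of J at the outlet or at the end, in percent of the E put in, highest first (zeta / epsilon / alpha / eta)
2. amount of J at the outlet or at the end, in percent of the E put in, zeta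
3. amount of J at the outlet or at the end, in percent of the E put in, epsilon
4. amount of J at the outlet or at the end, in percent of the E put in, alpha
5. amount of J at the outlet or at the end, in percent of the E put in, eta

I followed one molecule of G and asked its chance of becoming J. Over the first 4.00 h of Friday's run, J grew at 0.00185 M h⁻¹, read from a single reading, and that flask held 0.075 M of G. So I reckoned:

λ = 0.0247 h⁻¹

I called λ the spending chance of G: the fraction of the G present that turns to J per hour, with E held at its charge. The earlier runs differ in Z and hold G fixed, so a constant λ, pseudo-first-order in G, was my assumption and not a reading.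

Friday's flask and zeta look nearly the same, since their charges match and both end at 40 h. But Friday's G stood there from the start, while zeta's arrived steadily, so a dosed molecule stayed on average half of the dosing time. With s = λ times the dosing time = 0.987:

Friday's flask: chance = 1 − exp(−s) = 62.7%

zeta: chance = 1 − (1 − exp(−s))/s = 36.4%

Friday's chance on the G charge gives 94.1% of the E, more than the 81.8% read; the rule holds E at its charge. Zeta's chance gives 54.7% of the E as J, and leaves 63.6% of the G unspent.

The forecast gave epsilon > eta > zeta > alpha, with zeta 76%, epsilon 83%, alpha 61% and eta 81.7%, saying “G is fed at about the initial reaction rate”; its zeta stood above my figure.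

The flasks gave epsilon > eta > alpha > zeta: zeta 59.0%, epsilon 88.3%, alpha 63.6%, eta 81.0%.

    D → Z + J (k = 900 h⁻¹)
    E + Z ⇌ X (K = 42.0 M⁻¹, k = 1.10 × 10⁶ M⁻¹ h⁻¹)
    E + J → L (k = 0.0800 M⁻¹ h⁻¹)
    G + X ⇌ D (K = 16.0 M⁻¹, k = 9.10 × 10⁵ M⁻¹ h⁻¹)
    2 D → Q (k = 5800 M⁻¹ h⁻¹)

Zeta ended at 59.0% against my 54.7%, with 59% of its G left against the 63.6% that λ gave. With the falling back of D to G + X taken away, zeta's J rose from 59.0% to 96.3%, and zeta left for ten times the time gave 91.9%, so the J missing from zeta at 40 h stands on that falling back together with the time given. For the neighbour flask, zeta with 0.045 M of G, my rule keeps the chance at 36.4%, which gives 32.8% of the E as J, and that flask ended at 40.1%.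

The numbers in the tables were generated by integration for an exercise, and the scatter is random.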